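C25 eremophilane ester CNP0143497.3: total synthesis through an intramolecular Diels–Alder reaction of a glutamate-derived trienone

Feature: the ring B run C4–C3–C2–C1(O)–C10 is a 2-oxygenated glutaric chain. Ring A (C5–C10) is the dehydrogenated adduct of a 2-silyloxydiene C10=C9–C8=C7 with an isopropenyl ketone C5=C6 whose C4 carbonyl lies in that chain.
Cuts, in retrosynthetic order: C11=C13 and the allyl terminus at C12, the C1–O acyl bond, C7–C11, C4–C15, then C5–C10 and C6–C7 together, and in the open chain C4–C5 and C9=C10.
Forward: the trienone is assembled on a lactone derived from L-glutamic acid. One intramolecular Diels–Alder reaction then closes rings A and B, and C15, the C7 side chain and the C1 ester follow.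
Stereochemistry: C1 (S, chiral pool) sits equatorial in the chair-like transition state and so places C14 on the opposite face, which fixes C5. C10 is erased by dehydrogenation.
C4 (hydroboration) and C7 (enolate allylation) are set anti to axial C14. C1 is inverted to the axial β-ester in the Mitsunobu coupling, and C4' of the acid comes from an oxazolidinone-controlled methylation.

Key step: step 7

Remark: eremophilane numbering is used for the bicyclic compounds. C1 is the acyloxy carbon, C4 the carboxyl-bearing carbon, C5 quaternary, C7 the side-chain carbon, C8 the ketone, C14 the angular methyl, C15 the carboxyl carbon and C11–C13 the acrolein unit. Ring A is C5–C10 and ring B is C1–C5 plus C10. β is the face of C14. The transient C8 carbinol of step 10 is drawn as the expected β-alcohol; its epimer would give the same ketone in step 11.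

Step 1
Reactants: 1 (S)-5-(hydroxymethyl)dihydrofuran-2(3H)-one (commercial, made from L-glutamic acid)
Product: 2 (S)-4,5-dihydroxy-N-methoxy-N-methylpentanamide
Conditions: MeNH(OMe)·HCl, AlMe3, CH2Cl2, 0 °C to rt
Reagents that add atoms: N,O-dimethylhydroxylamine hydrochloride, CNOC.Cl
Why: Aluminium amide aminolysis of a lactone (Weinreb amide formation) opens the ring at the C4 carbonyl only, leaves the C1 carbinol centre untouched, and the excess reagent merely holds the free hydroxyl as its aluminium alkoxide.

Step 2
Reactants: 2 (S)-4,5-dihydroxy-N-methoxy-N-methylpentanamide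
Product: 3 (S)-4,5-bis(tert-butyldimethylsilyloxy)-N-methoxy-N-methylpentanamide
Conditions: TBSCl, imidazole, DMF, rt (on the freshly made diol)
Reagents that add atoms: tert-butyldimethylsilyl chloride, CC(C)(C)[Si](C)(C)Cl
Why: Imidazole-promoted silylation of both hydroxyls removes the C1 hydroxyl that would otherwise re-close the lactone and installs the bulky C1 group that later steers the cycloaddition.

Step 3
Reactants: 3 (S)-4,5-bis(tert-butyldimethylsilyloxy)-N-methoxy-N-methylpentanamide
Product: 4 (S)-4-(tert-butyldimethylsilyloxy)-5-hydroxy-N-methoxy-N-methylpentanamide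
Conditions: HF·pyridine, pyridine, THF, 0 °C
Reagents that add atoms: none
Why: Selective desilylation works because buffered HF·pyridine cleaves the unhindered primary C10 silyl ether much faster than the secondary C1 ether, a standard differentiation of 1,2-bis(silyl ethers).

Step 4
Reactants: 4 (S)-4-(tert-butyldimethylsilyloxy)-5-hydroxy-N-methoxy-N-methylpentanamide; 5 1-(triphenylphosphoranylidene)propan-2-one
Product: 7 (S,E)-4-(tert-butyldimethylsilyloxy)-N-methoxy-N-methyl-7-oxooct-5-enamide, via α-silyloxy aldehyde 6 (not isolated)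
Conditions: Dess–Martin periodinane, CH2Cl2, 0 °C to rt; then 5, rt to 40 °C
Reagents that add atoms: none
Why: Dess–Martin oxidation followed in the same flask by Wittig olefination reaches the aldehyde by oxidation, so the Weinreb amide never meets a hydride, the epimerisable α-silyloxy aldehyde is not isolated, and the stabilised ylide gives the (E)-alkene C9=C10.

Step 5
Reactants: 7 (S,E)-4-(tert-butyldimethylsilyloxy)-N-methoxy-N-methyl-7-oxooct-5-enamide
Product: 8 (S,E)-4,7-bis(tert-butyldimethylsilyloxy)-N-methoxy-N-methylocta-5,7-dienamide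
Conditions: TBSOTf, Et3N, CH2Cl2, −78 to 0 °C
Reagents that add atoms: tert-butyldimethylsilyl triflate, CC(C)(C)[Si](C)(C)OS(=O)(=O)C(F)(F)F
Why: Soft enolisation with a silyl triflate and a tertiary amine deprotonates the methyl group (C7) of the (E)-enone under kinetic control and gives the cross-conjugated 2-silyloxydiene, while the amide is not enolised under these conditions.

Step 6
Reactants: 8 (S,E)-4,7-bis(tert-butyldimethylsilyloxy)-N-methoxy-N-methylocta-5,7-dienamide; 9 isopropenylmagnesium bromide
Product: 11 (S,E)-6,9-bis(tert-butyldimethylsilyloxy)-2-methyldeca-1,7,9-trien-3-one, via magnesium hemiaminal chelate 10 (not isolated)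
Conditions: 9, THF, −78 to −20 °C; cold pH 7 phosphate buffer
Reagents that add atoms: none
Why: In this Weinreb ketone synthesis the five-membered magnesium chelate holds the tetrahedral adduct until the quench, so a single isopropenyl group reaches C4, the silyl dienol ether is inert to the Grignard reagent, and the cold neutral quench keeps it from hydrolysing.

Step 7
Reactants: 11 (S,E)-6,9-bis(tert-butyldimethylsilyloxy)-2-methyldeca-1,7,9-trien-3-one
Product: 12 (4S,4aR,8aS)-4,6-bis(tert-butyldimethylsilyloxy)-8a-methyl-3,4,4a,7,8,8a-hexahydronaphthalen-1(2H)-one (cis-fused; eremophilane descriptors 1S,5S,10R; 1α-silyloxy, 10β-H, 14β-methyl)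
Conditions: toluene (0.02 M), BHT (cat.), 100 °C, base-washed glassware
Reagents that add atoms: none
Why: The reaction is a thermal, concerted but asynchronous normal-demand [4+2] cycloaddition in which C7, the nucleophilic terminus of the 2-silyloxydiene, leads the bonding to the enone β-carbon C6 while C10 closes on C5; the polarity and the four-atom tether C1–C4 both allow only this fused orientation. The closest known reaction type is the intramolecular Diels–Alder reaction of 1,7,9-decatrien-3-ones, here with the diene made more nucleophilic by the silyloxy group. Ring A (C5–C10) is the new cyclohexene formed by the cycloaddition itself and keeps C8=C9 as a regiodefined silyl enol ether, whereas ring B (C1–C5, C10) closes as a six-membered carbocycle through the C5–C10 bond with the tether folded as a chair. C10 follows from the (E)-geometry of C9=C10 and from the preferred endo placement of the C4 carbonyl under the diene, which gives the cis ring fusion with 10-H cis to C14. C5 is controlled by C1, because the chair with the silyloxy group equatorial is favoured (an axial C1–O would be 1,3-diaxial to the methyl on C5) and this chair delivers C14 to the face opposite to C1–O, so the (S)-configured chain leads to the natural configuration at C5. Only dienophile-face selectivity is needed, since the carbonyl-exo, trans-fused chair with equatorial silyloxy gives the same C1/C5 relationship and C10 is erased in step 9.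

Step 8
Reactants: 12 cis-fused decalone (1S,5S,10R)
Product: 13 (4S,4aR,8aS)-4,6-bis(tert-butyldimethylsilyloxy)-8a-methyl-1-methylidene-1,2,3,4,4a,7,8,8a-octahydronaphthalene (C4=C15 exocyclic methylene)
Conditions: Ph3PCH3Br, KOtBu, toluene, rt to 80 °C
Reagents that add atoms: methyltriphenylphosphonium bromide, C[P+](c1ccccc1)(c1ccccc1)c1ccccc1.[Br-]
Why: Wittig methylenation with the ylide generated by KOtBu is the standard way to methylenate ketones flanked by a quaternary carbon, C3 is the only enolisable position and bears no stereocentre, and both silyl groups tolerate the basic anhydrous medium, so C8 stays masked while C4 reacts.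

Step 9
Reactants: 13 C4-methylidene bis(silyl ether)
Product: 14 (4aR,8S)-8-(tert-butyldimethylsilyloxy)-4a-methyl-5-methylidene-4,4a,5,6,7,8-hexahydronaphthalen-2(3H)-one (C9=C10 enone, 1α-silyloxy)
Conditions: Pd(OAc)2 (1.1 equiv), MeCN, rt to 40 °C
Reagents that add atoms: none
Why: In the Saegusa–Ito oxidation the silyl enol ether is transmetalated to a palladium enolate bound at C9 and β-hydride elimination of 10-H places the alkene at C9=C10 as fixed by the cycloaddition, which also removes C10 as a stereocentre so that any trans-fused adduct converges, while the isolated 1,1-disubstituted alkene is a spectator.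

Step 10
Reactants: 14 C9=C10 enone with C4=C15 methylene
Product: 16 (2S,4aR,5S,8S)-8-(tert-butyldimethylsilyloxy)-5-(hydroxymethyl)-4a-methyl-2,3,4,4a,5,6,7,8-octahydronaphthalen-2-ol, via bis(9-BBN) adduct 15 (not isolated)
Conditions: 9-BBN (3 equiv), THF, 0 to 40 °C; then NaOH, H2O2, 0 °C to rt
Reagents that add atoms: hydrogen peroxide, OO
Why: Hydroboration–oxidation with 9-BBN attacks C4=C15 from the α face, away from the axial C14 on the neighbouring carbon, so boron goes to C15, hydrogen to C4α and C15 ends β (equatorial, cis to C14); the reagent also reduces the C8 enone 1,2 as it is known to do (repaired in step 11), and the hindered trisubstituted C9=C10 stays untouched.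

Step 11
Reactants: 16 C8,C15-diol
Product: 17 (1S,4S,8aR)-4-(tert-butyldimethylsilyloxy)-8a-methyl-6-oxo-1,2,3,4,6,7,8,8a-octahydronaphthalene-1-carboxylic acid
Conditions: TEMPO (cat.), PhI(OAc)2, MeCN/H2O, rt
Reagents that add atoms: water, O
Why: Oxoammonium (TEMPO) oxidation in aqueous acetonitrile carries the primary C15 alcohol through the aldehyde hydrate to the acid and returns the allylic C8 alcohol to the enone in the same operation, under mild conditions that spare the silyl ether and the equatorial C4 substituent.

Step 12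
Reactants: 17 keto acid
Product: 18 tert-butyl (1S,4S,8aR)-4-(tert-butyldimethylsilyloxy)-8a-methyl-6-oxo-1,2,3,4,6,7,8,8a-octahydronaphthalene-1-carboxylate
Conditions: Cl3CC(=NH)OtBu, BF3·OEt2 (cat.), CH2Cl2/cyclohexane, rt
Reagents that add atoms: tert-butyl 2,2,2-trichloroacetimidate, CC(C)(C)OC(=N)C(Cl)(Cl)Cl
Why: Trichloroacetimidate esterification alkylates the carboxyl oxygen by tert-butyl cation transfer, so the crowding around the C15 carbonyl next to the quaternary carbon does not matter, and the ester will resist the base and the Mitsunobu conditions to come.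

Step 13
Reactants: 18 tert-butyl ester enone
Product: 20 tert-butyl (1S,4S,7R,8aR)-7-allyl-4-(tert-butyldimethylsilyloxy)-8a-methyl-6-oxo-1,2,3,4,6,7,8,8a-octahydronaphthalene-1-carboxylate (7α-allyl), via lithium cross-conjugated dienolate 19 (not isolated)
Conditions: LiN(iPr)2 (1.05 equiv), THF, −78 °C; then allyl bromide, DMPU, −78 to −30 °C
Reagents that add atoms: allyl bromide, C=CCBr
Why: Kinetic enolate alkylation works because LiN(iPr)2 removes the α' proton at C7 (far more acidic than the hindered C4–H of the tert-butyl ester), and the dienolate is allylated on the α face anti to the pseudoaxial C14, giving the equatorial 7α-allyl group, which is also the thermodynamically preferred epimer.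

Step 14
Reactants: 20 7α-allyl silyl ether
Product: 21 tert-butyl (1S,4S,7R,8aR)-7-allyl-4-hydroxy-8a-methyl-6-oxo-1,2,3,4,6,7,8,8a-octahydronaphthalene-1-carboxylate (1α-alcohol)
Conditions: HF·pyridine, THF, 0 °C to rt
Reagents that add atoms: none
Why: Fluoride-driven desilylation under weakly acidic conditions frees the allylic C1 alcohol without touching the tert-butyl ester and without the basicity that could disturb C7.

Step 15
Reactants: 22 hexanoic acid; 23 (R)-4-benzyloxazolidin-2-one
Product: 25 (R)-4-benzyl-3-hexanoyloxazolidin-2-one, via hexanoic pivalic anhydride 24 (not isolated)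
Conditions: pivaloyl chloride, Et3N, THF, −20 °C; then 23, LiCl, rt
Reagents that add atoms: none
Why: In this mixed-anhydride N-acylation the oxazolidinone, activated by LiCl and Et3N, attacks the unhindered hexanoyl carbonyl of the pivalic mixed anhydride.

Step 16
Reactants: 25 (R)-4-benzyl-3-hexanoyloxazolidin-2-one
Product: 27 (R)-4-benzyl-3-[(R)-2-methylhexanoyl]oxazolidin-2-one, via chelated (Z)-sodium enolate 26 (not isolated)
Conditions: NaN(SiMe3)2, THF, −78 °C; then MeI
Reagents that add atoms: iodomethane, CI
Why: In the Evans alkylation the chelated (Z)-enolate is methylated on the face opposite to the benzyl group of the (R)-auxiliary, which sets the (R)-configured methyl-bearing centre that becomes C4' of the ester side chain.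

Step 17
Reactants: 27 (R)-4-benzyl-3-[(R)-2-methylhexanoyl]oxazolidin-2-one
Product: 28 (R)-2-methylhexan-1-ol
Conditions: LiBH4, H2O (1 equiv), Et2O, 0 °C
Reagents that add atoms: none
Why: Reductive removal of the auxiliary with LiBH4 attacks the exocyclic imide carbonyl and gives the primary alcohol without enolisation, so the new centre is kept.

Step 18
Reactants: 28 (R)-2-methylhexan-1-ol; 29 ethyl 2-(triphenylphosphoranylidene)propanoate
Product: 31 ethyl (R,E)-2,4-dimethyloct-2-enoate, via (R)-2-methylhexanal 30 (not isolated)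
Conditions: Dess–Martin periodinane, CH2Cl2, 0 °C to rt; then 29, rt
Reagents that add atoms: none
Why: Tandem Dess–Martin oxidation and Wittig olefination trap the volatile, epimerisable α-branched aldehyde as it forms, and the α-methyl stabilised ylide gives the (E)-trisubstituted enoate.

Step 19
Reactants: 31 ethyl (R,E)-2,4-dimethyloct-2-enoate
Product: 32 (R,E)-2,4-dimethyloct-2-enoic acid
Conditions: LiOH, THF/MeOH/H2O, rt to 40 °C; then aq. HCl
Reagents that add atoms: lithium hydroxide, [Li+].[OH-]
Why: Saponification of the ethyl ester leaves the alkene geometry and the γ-stereocentre alone because the conjugated carboxylate is not deprotonated at C4' under these conditions.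

Step 20
Reactants: 21 1α-alcohol; 32 (R,E)-2,4-dimethyloct-2-enoic acid
Product: 33 tert-butyl (1S,4R,7R,8aR)-7-allyl-4-{[(2E,4R)-2,4-dimethyloct-2-enoyl]oxy}-8a-methyl-6-oxo-1,2,3,4,6,7,8,8a-octahydronaphthalene-1-carboxylate (1β-ester)
Conditions: PPh3, DIAD, toluene, 0 °C to rt
Reagents that add atoms: none
Why: In the Mitsunobu esterification the equatorial 1α-alkoxyphosphonium ion, which has no antiperiplanar hydrogen on C2 for elimination, is displaced by the carboxylate in an SN2 process with inversion, so acylation and correction of C1 to the axial β (R) configuration happen in one step.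

Step 21
Reactants: 33 1β-ester tert-butyl ester
Product: 34 (1S,4R,7R,8aR)-7-allyl-4-{[(2E,4R)-2,4-dimethyloct-2-enoyl]oxy}-8a-methyl-6-oxo-1,2,3,4,6,7,8,8a-octahydronaphthalene-1-carboxylic acid
Conditions: TFA/CH2Cl2 (1:3), 0 °C to rt
Reagents that add atoms: none
Why: Acidolysis of the tert-butyl ester (loss of isobutene) spares the C1 ester, whose ionisation is disfavoured next to the electron-poor enone, and it is placed here so that the later 1,4-keto aldehyde and enal never meet strong acid.

Step 22
Reactants: 34 7α-allyl acid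
Product: 36 (1S,4R,7S,8aR)-4-{[(2E,4R)-2,4-dimethyloct-2-enoyl]oxy}-8a-methyl-6-oxo-7-(2-oxoethyl)-1,2,3,4,6,7,8,8a-octahydronaphthalene-1-carboxylic acid, via terminal 1,2-diol 35 (not isolated)
Conditions: OsO4 (cat.), NaIO4, 2,6-lutidine, dioxane/H2O, rt; mildly acidic extraction
Reagents that add atoms: osmium tetroxide, O=[Os](=O)(=O)=O (delivers the oxygen and is regenerated by sodium periodate, [Na+].[O-]I(=O)(=O)=O)
Why: In the Lemieux–Johnson oxidation OsO4 dihydroxylates the only electron-rich, monosubstituted alkene, whereas the enone and the enoate are trisubstituted and electron-poor, and periodate cleaves the diol to the C12 aldehyde.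

Step 23
Reactants: 36 keto aldehyde acid
Product: 37 target, (1S,4R,7S,8aR)-4-{[(2E,4R)-2,4-dimethyloct-2-enoyl]oxy}-8a-methyl-6-oxo-7-(3-oxoprop-1-en-2-yl)-1,2,3,4,6,7,8,8a-octahydronaphthalene-1-carboxylic acid
Conditions: 37% aq. HCHO, pyrrolidine (cat.), propionic acid (cat.), iPrOH, 40 °C
Reagents that add atoms: formaldehyde, C=O
Why: In this amine/acid-catalysed Mannich condensation–elimination (organocatalytic α-methylenation of an aldehyde) only the unhindered aldehyde forms an enamine, which reacts at C11 with formaldehyde and loses the amine to give C11=C13, and the near-neutral medium should keep the equatorial C7 centre and stop the new alkene from migrating into conjugation with C8.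

Compound list
1 | (S)-5-(hydroxymethyl)dihydrofuran-2(3H)-one | O=C1CC[C@@H](CO)O1 | starting material
2 | (S)-4,5-dihydroxy-N-methoxy-N-methylpentanamide | CON(C)C(=O)CC[C@@H](CO)O | intermediate
3 | (S)-4,5-bis(tert-butyldimethylsilyloxy)-N-methoxy-N-methylpentanamide | CON(C)C(=O)CC[C@@H](CO[Si](C)(C)C(C)(C)C)O[Si](C)(C)C(C)(C)C | intermediate
4 | (S)-4-(tert-butyldimethylsilyloxy)-5-hydroxy-N-methoxy-N-methylpentanamide | CON(C)C(=O)CC[C@@H](CO)O[Si](C)(C)C(C)(C)C | intermediate
5 | 1-(triphenylphosphoranylidene)propan-2-one | CC(=O)C=P(c1ccccc1)(c1ccccc1)c1ccccc1 | starting material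
6 | (S)-4-(tert-butyldimethylsilyloxy)-N-methoxy-N-methyl-5-oxopentanamide (not isolated) | CON(C)C(=O)CC[C@@H](C=O)O[Si](C)(C)C(C)(C)C | intermediate
7 | (S,E)-4-(tert-butyldimethylsilyloxy)-N-methoxy-N-methyl-7-oxooct-5-enamide | CON(C)C(=O)CC[C@@H](/C=C/C(C)=O)O[Si](C)(C)C(C)(C)C | intermediate
8 | (S,E)-4,7-bis(tert-butyldimethylsilyloxy)-N-methoxy-N-methylocta-5,7-dienamide | CON(C)C(=O)CC[C@@H](/C=C/C(=C)O[Si](C)(C)C(C)(C)C)O[Si](C)(C)C(C)(C)C | intermediate
9 | isopropenylmagnesium bromide | C=C(C)[Mg]Br | starting material
10 | magnesium hemiaminal chelate at C4 (not isolated) | C=C(C)C(O[Mg]Br)(N(C)OC)CC[C@@H](/C=C/C(=C)O[Si](C)(C)C(C)(C)C)O[Si](C)(C)C(C)(C)C | intermediate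
11 | (S,E)-6,9-bis(tert-butyldimethylsilyloxy)-2-methyldeca-1,7,9-trien-3-one | C=C(C)C(=O)CC[C@@H](/C=C/C(=C)O[Si](C)(C)C(C)(C)C)O[Si](C)(C)C(C)(C)C | intermediate
12 | (4S,4aR,8aS)-4,6-bis(tert-butyldimethylsilyloxy)-8a-methyl-3,4,4a,7,8,8a-hexahydronaphthalen-1(2H)-one | CC(C)(C)[Si](C)(C)OC1=C[C@H]2[C@@H](O[Si](C)(C)C(C)(C)C)CCC(=O)[C@@]2(C)CC1 | intermediate
13 | (4S,4aR,8aS)-4,6-bis(tert-butyldimethylsilyloxy)-8a-methyl-1-methylidene-1,2,3,4,4a,7,8,8a-octahydronaphthalene | CC(C)(C)[Si](C)(C)OC1=C[C@H]2[C@@H](O[Si](C)(C)C(C)(C)C)CCC(=C)[C@@]2(C)CC1 | intermediate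
14 | (4aR,8S)-8-(tert-butyldimethylsilyloxy)-4a-methyl-5-methylidene-4,4a,5,6,7,8-hexahydronaphthalen-2(3H)-one | O=C1C=C2[C@@H](O[Si](C)(C)C(C)(C)C)CCC(=C)[C@@]2(C)CC1 | intermediate
15 | C15-(9-BBN) borane, C8-O-(9-BBN) borinate (not isolated) | C12CCCC(CCC1)B2O[C@@H]1C=C2[C@@H](O[Si](C)(C)C(C)(C)C)CC[C@H](CB3C4CCCC3CCC4)[C@@]2(C)CC1 | intermediate
16 | (2S,4aR,5S,8S)-8-(tert-butyldimethylsilyloxy)-5-(hydroxymethyl)-4a-methyl-2,3,4,4a,5,6,7,8-octahydronaphthalen-2-ol | O[C@@H]1C=C2[C@@H](O[Si](C)(C)C(C)(C)C)CC[C@H](CO)[C@@]2(C)CC1 | intermediate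
17 | (1S,4S,8aR)-4-(tert-butyldimethylsilyloxy)-8a-methyl-6-oxo-1,2,3,4,6,7,8,8a-octahydronaphthalene-1-carboxylic acid | O=C1C=C2[C@@H](O[Si](C)(C)C(C)(C)C)CC[C@H](C(=O)O)[C@@]2(C)CC1 | intermediate
18 | tert-butyl ester of 17 | O=C1C=C2[C@@H](O[Si](C)(C)C(C)(C)C)CC[C@H](C(=O)OC(C)(C)C)[C@@]2(C)CC1 | intermediate
19 | lithium cross-conjugated dienolate of 18 (C7=C8–OLi, not isolated) | [Li]OC=1C=C2[C@@H](O[Si](C)(C)C(C)(C)C)CC[C@H](C(=O)OC(C)(C)C)[C@@]2(C)CC=1 | intermediate
20 | tert-butyl (1S,4S,7R,8aR)-7-allyl-4-(tert-butyldimethylsilyloxy)-8a-methyl-6-oxo-1,2,3,4,6,7,8,8a-octahydronaphthalene-1-carboxylate | O=C1C=C2[C@@H](O[Si](C)(C)C(C)(C)C)CC[C@H](C(=O)OC(C)(C)C)[C@@]2(C)C[C@H]1CC=C | intermediate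
21 | tert-butyl (1S,4S,7R,8aR)-7-allyl-4-hydroxy-8a-methyl-6-oxo-1,2,3,4,6,7,8,8a-octahydronaphthalene-1-carboxylate | O=C1C=C2[C@@H](O)CC[C@H](C(=O)OC(C)(C)C)[C@@]2(C)C[C@H]1CC=C | intermediate
22 | hexanoic acid | CCCCCC(=O)O | starting material
23 | (R)-4-benzyloxazolidin-2-one | O=C1N[C@H](Cc2ccccc2)CO1 | starting material
24 | hexanoic pivalic anhydride (not isolated) | CCCCCC(=O)OC(=O)C(C)(C)C | intermediate
25 | (R)-4-benzyl-3-hexanoyloxazolidin-2-one | CCCCCC(=O)N1[C@H](Cc2ccccc2)COC1=O | intermediate
26 | (Z)-sodium enolate of 25 (not isolated) | CCCC/C=C(\O[Na])N1[C@H](Cc2ccccc2)COC1=O | intermediate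
27 | (R)-4-benzyl-3-[(R)-2-methylhexanoyl]oxazolidin-2-one | CCCC[C@@H](C)C(=O)N1[C@H](Cc2ccccc2)COC1=O | intermediate
28 | (R)-2-methylhexan-1-ol | CCCC[C@@H](C)CO | intermediate
29 | ethyl 2-(triphenylphosphoranylidene)propanoate | CCOC(=O)C(C)=P(c1ccccc1)(c1ccccc1)c1ccccc1 | starting material
30 | (R)-2-methylhexanal (not isolated) | CCCC[C@@H](C)C=O | intermediate
31 | ethyl (R,E)-2,4-dimethyloct-2-enoate | CCOC(=O)/C(C)=C/[C@H](C)CCCC | intermediate
32 | (R,E)-2,4-dimethyloct-2-enoic acid | OC(=O)/C(C)=C/[C@H](C)CCCC | intermediate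
33 | tert-butyl (1S,4R,7R,8aR)-7-allyl-4-{[(2E,4R)-2,4-dimethyloct-2-enoyl]oxy}-8a-methyl-6-oxo-1,2,3,4,6,7,8,8a-octahydronaphthalene-1-carboxylate | O=C1C=C2[C@H](OC(=O)/C(C)=C/[C@H](C)CCCC)CC[C@H](C(=O)OC(C)(C)C)[C@@]2(C)C[C@H]1CC=C | intermediate
34 | free C15 acid of 33 | O=C1C=C2[C@H](OC(=O)/C(C)=C/[C@H](C)CCCC)CC[C@H](C(=O)O)[C@@]2(C)C[C@H]1CC=C | intermediate
35 | terminal 1,2-diol from 34 (carbinol epimers, not isolated) | O=C1C=C2[C@H](OC(=O)/C(C)=C/[C@H](C)CCCC)CC[C@H](C(=O)O)[C@@]2(C)C[C@H]1CC(O)CO | intermediate
36 | (1S,4R,7S,8aR)-4-{[(2E,4R)-2,4-dimethyloct-2-enoyl]oxy}-8a-methyl-6-oxo-7-(2-oxoethyl)-1,2,3,4,6,7,8,8a-octahydronaphthalene-1-carboxylic acid | O=C1C=C2[C@H](OC(=O)/C(C)=C/[C@H](C)CCCC)CC[C@H](C(=O)O)[C@@]2(C)C[C@H]1CC=O | intermediate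
37 | CNP0143497.3 (eremophilane descriptors 1R,4S,5R,7S; side chain 2'E,4'R) | C=C(C=O)[C@@H]1C[C@@]2(C)C(=CC1=O)[C@H](OC(=O)/C(C)=C/[C@H](C)CCCC)CC[C@@H]2C(=O)O | target

Total step count: 23 (18 in the main line, 5 for the side-chain acid).
Longest linear sequence: 18 steps (steps 1–14 and 20–23).

Steps most likely to fail

1. Step 20, Mitsunobu inversion at C1.
- Risk: displacement may be slow because the carboxylate has to enter on the β face beside the axial C14. The activated alcohol could then be diverted into elimination towards C2, or into acylation with retention.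

2. Step 7, the cycloaddition.
- Risk: dienophile-face selectivity may erode if the small oxygen substituent does not hold the equatorial position firmly. The silyl dienol ether may also be lost thermally before the sluggish α-methyl enone reacts.
- Fallback: stereocontrol and activation are moved from the substrate to a reagent.
  - Compound 11 is cyclised at −78 to −40 °C with a chiral cationic oxazaborolidine Lewis acid, prepared from diphenylprolinol, o-tolylboronic acid and Tf2NH, which binds the C4 carbonyl.
  - The catalyst enantiomer is chosen so that its face preference reinforces that of C1.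
  - This is a known type of catalytic asymmetric Diels–Alder reaction of 2-silyloxydienes with enones. It forms the same two bonds, sets out from 11 and comes back at 12 without any new compound.

3. Step 10, hydroboration at C4=C15.
- Risk: addition to the alkene next to the quaternary carbon may be sluggish or poorly face-selective, and conjugate reduction of the enone may compete.
- Fallback (one-carbon homologation through an enol ether), setting out from 12:
  - Wittig reaction with Ph3P=CHOMe (MeOCH2PPh3Cl, KOtBu, THF) gives the C4-methoxymethylidene bis(enol ether) F1.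
  - Saegusa–Ito oxidation with Pd(OAc)2 consumes only the silyl enol ether and gives the enone enol ether F2.
  - Aqueous acid hydrolysis protonates C4 from the α face. A brief K2CO3/MeOH equilibration then secures the equatorial 4β-carbaldehyde F3.
  - Pinnick oxidation (NaClO2, NaH2PO4, 2-methyl-2-butene, tBuOH/H2O) comes back to the route at 17.

Further compounds
F0 | step 7 | none | none
F1 | step 10 | C4-methoxymethylidene analogue of 12 (E/Z mixture) | CC(C)(C)[Si](C)(C)OC1=C[C@H]2[C@@H](O[Si](C)(C)C(C)(C)C)CCC(=COC)[C@@]2(C)CC1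
F2 | step 10 | (4aR,8S)-8-(tert-butyldimethylsilyloxy)-5-(methoxymethylidene)-4a-methyl-4,4a,5,6,7,8-hexahydronaphthalen-2(3H)-one | O=C1C=C2[C@@H](O[Si](C)(C)C(C)(C)C)CCC(=COC)[C@@]2(C)CC1
F3 | step 10 | (1S,4S,8aR)-4-(tert-butyldimethylsilyloxy)-8a-methyl-6-oxo-1,2,3,4,6,7,8,8a-octahydronaphthalene-1-carbaldehyde | O=C1C=C2[C@@H](O[Si](C)(C)C(C)(C)C)CC[C@H](C=O)[C@@]2(C)CC1
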